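**Strategy.** The side chain contains a 1,5-dien-3-ol, C2'=C3'(Me)–C4'H2–C5'H(OH)–C6'=C7', which is the retron of a [2,3]-Wittig rearrangement. The C4'–C5' bond is therefore disconnected through a temporary C2'–O–C5' ether: an (S)-aryl-substituted 2-methylallylic carbinol (C1'–C4') is O-alkylated with an (E)-allylic bromide carrying C5'–C13', and the bis-allylic ether is rearranged. In one operation this joins the two halves by a C–C bond, relays the easily set C2' configuration to the C5' carbinol, and creates the E-C2'=C3' alkene, so no β,γ-unsaturated aldehyde is ever needed. C11' is bought with (S)-citronellal; C12' is set by proline catalysis.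

Key step: step 14

Remark: side-chain carbons are numbered C1' (benzylic CH2) to C15'; the target is (2'E,5'R,6'E,11'S,12'R).
Assumption: (S)-citronellal of high enantiomeric purity and the L-fructose-derived enantiomer of the Shi ketone are taken as commercial.

**Step 1**
Reactants: 1 4-methoxy-2-methylphenol; 2 1-bromo-3-methylbut-2-ene
Product: 3 4-methoxy-2-methyl-6-(3-methylbut-2-en-1-yl)phenol
Conditions: NaH, toluene, 0 °C → rt
Reagents that add atoms: none
Why: In a non-polar solvent the sodium phenoxide reacts as a tight ion pair at the ortho carbon (C-alkylation of a phenoxide), and C6 is the only free ortho position, so the prenyl group should enter there.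

**Step 2**
Reactants: 3 4-methoxy-2-methyl-6-(3-methylbut-2-en-1-yl)phenol
Product: 4 triisopropyl[4-methoxy-2-methyl-6-(3-methylbut-2-en-1-yl)phenoxy]silane
Conditions: TIPSOTf, 2,6-lutidine, CH2Cl2, 0 °C → rt
Reagents that add atoms: triisopropylsilyl trifluoromethanesulfonate CC(C)[Si](OS(=O)(=O)C(F)(F)F)(C(C)C)C(C)C
Why: Silylation of the hindered phenol with a silyl triflate; TIPS is chosen because it should survive carbonate buffer, hydride and alkyllithium and should not migrate to a neighbouring alkoxide.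

**Step 3**
Reactants: 4 triisopropyl[4-methoxy-2-methyl-6-(3-methylbut-2-en-1-yl)phenoxy]silane
Product: 5 (S)-3-{[5-methoxy-3-methyl-2-(triisopropylsilyloxy)phenyl]methyl}-2,2-dimethyloxirane
Conditions: L-fructose-derived Shi ketone (30 mol %), Oxone, K2CO3, Bu4NHSO4, MeCN/DMM–aq. borate buffer (pH 10.5), 0 °C
Reagents that add atoms: Oxone (potassium peroxymonosulfate) [K+].[O-]S(=O)(=O)OO
Why: Shi asymmetric epoxidation of a trisubstituted alkene through a spiro dioxirane transition state; the L-fructose-derived ketone should deliver oxygen to the face that makes the CH carbon (C2') S.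

**Step 4**
Reactants: 5 (S)-3-{[5-methoxy-3-methyl-2-(triisopropylsilyloxy)phenyl]methyl}-2,2-dimethyloxirane
Product: 6 (S)-1-[5-methoxy-3-methyl-2-(triisopropylsilyloxy)phenyl]-3-methylbut-3-en-2-ol
Conditions: Et2Al(TMP) [from TMP, n-BuLi, Et2AlCl], toluene, 0 °C
Reagents that add atoms: none
Why: Aluminium-amide isomerization of an epoxide to an allylic alcohol: the C–O bond at the tertiary carbon breaks while a methyl proton is removed syn, so the C2'–O bond is untouched and the S configuration should be retained.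

**Step 5**
Reactants: 7 (S)-citronellal
Product: 9 (2R,3S)-2-(anilinooxy)-3,7-dimethyloct-6-en-1-ol, via aminooxy aldehyde 8 (not isolated)
Conditions: PhNO, L-proline (20 mol %), CHCl3, 4 °C; then NaBH4, EtOH, 0 °C
Reagents that add atoms: nitrosobenzene O=Nc1ccccc1
Why: Proline-catalysed α-aminoxylation (nitroso aldol) through the E-enamine with acid-directed O-attack; L-proline should set the 2R centre (C12') under catalyst control irrespective of the C3 methyl, and reduction in the same flask prevents epimerization of the α-oxy aldehyde.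

**Step 6**
Reactants: 9 (2R,3S)-2-(anilinooxy)-3,7-dimethyloct-6-en-1-ol
Product: 10 (2R,3S)-3,7-dimethyloct-6-ene-1,2-diol
Conditions: Zn dust, AcOH/THF, rt
Reagents that add atoms: none
Why: Reductive N–O cleavage by zinc in acetic acid, which should leave the alkene and both stereocentres untouched.

**Step 7**
Reactants: 10 (2R,3S)-3,7-dimethyloct-6-ene-1,2-diol
Product: 11 (2R,3S)-3,7-dimethyl-1,2-bis(triethylsilyloxy)oct-6-ene
Conditions: TESCl, imidazole, DMF, 0 °C → rt
Reagents that add atoms: chlorotriethylsilane CC[Si](Cl)(CC)CC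
Why: Standard silylation of a primary and a secondary alcohol; two TES groups are used so that the primary one can later be oxidized directly.

**Step 8**
Reactants: 11 (2R,3S)-3,7-dimethyl-1,2-bis(triethylsilyloxy)oct-6-ene
Product: 12 (4S,5R)-4-methyl-5,6-bis(triethylsilyloxy)hexan-1-ol
Conditions: O3, CH2Cl2/MeOH, −78 °C; then NaBH4, −78 → 0 °C
Reagents that add atoms: ozone [O-][O+]=O
Why: Ozonolysis of the only alkene with reductive borohydride work-up should give the primary alcohol at C8'.

**Step 9**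
Reactants: 12 (4S,5R)-4-methyl-5,6-bis(triethylsilyloxy)hexan-1-ol
Product: 13 (2R,3S)-6-iodo-3-methyl-1,2-bis(triethylsilyloxy)hexane
Conditions: I2, PPh3, imidazole, CH2Cl2, 0 °C
Reagents that add atoms: iodine II
Why: Appel-type iodination of a primary alcohol under imidazole buffering, which the TES ethers should tolerate.

**Step 10**
Reactants: 13 (2R,3S)-6-iodo-3-methyl-1,2-bis(triethylsilyloxy)hexane
Product: 14 (2R,3S)-3-methyl-1,2-bis(triethylsilyloxy)oct-7-yne
Conditions: lithium acetylide–ethylenediamine complex, DMSO/THF, 0 °C → rt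
Reagents that add atoms: lithium acetylide–ethylenediamine complex [Li+].[C-]#C.NCCN
Why: SN2 alkylation of lithium acetylide by an unhindered primary iodide in a dipolar aprotic medium.

**Step 11**
Reactants: 14 (2R,3S)-3-methyl-1,2-bis(triethylsilyloxy)oct-7-yne
Product: 16 (2E,7S,8R)-3,7-dimethyl-8,9-bis(triethylsilyloxy)non-2-en-1-ol, via alkenylalane 15 (not isolated)
Conditions: Me3Al, Cp2ZrCl2 (25 mol %), CH2Cl2, 0 °C → rt; then n-BuLi, THF, −78 °C; (CH2O)n, −78 °C → rt
Reagents that add atoms: trimethylaluminium C[Al](C)C; paraformaldehyde (as formaldehyde) C=O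
Why: Negishi zirconium-catalysed carboalumination adds Me–Al syn with methyl at the internal carbon, and the alkenylalanate adds to formaldehyde with retention, which should fix the E-C6'=C7' geometry.

**Step 12**
Reactants: 16 (2E,7S,8R)-3,7-dimethyl-8,9-bis(triethylsilyloxy)non-2-en-1-ol
Product: 17 (2E,7S,8R)-1-bromo-3,7-dimethyl-8,9-bis(triethylsilyloxy)non-2-ene
Conditions: CBr4, PPh3, CH2Cl2, 0 °C
Reagents that add atoms: carbon tetrabromide BrC(Br)(Br)Br
Why: Appel bromination of a primary allylic alcohol under neutral conditions, which should proceed without allylic transposition or loss of the TES ethers.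

**Step 13**
Reactants: 6 (S)-1-[5-methoxy-3-methyl-2-(triisopropylsilyloxy)phenyl]-3-methylbut-3-en-2-ol; 17 (2E,7S,8R)-1-bromo-3,7-dimethyl-8,9-bis(triethylsilyloxy)non-2-ene
Product: 18 (2'S)-bis-allylic ether in which O2' of 6 carries the (2E,7S,8R)-3,7-dimethyl-8,9-bis(triethylsilyloxy)non-2-en-1-yl group of 17
Conditions: NaH, Bu4NI (cat.), THF/DMF, 0 °C → rt
Reagents that add atoms: none
Why: Williamson etherification by SN2 displacement of the primary allylic bromide with the sodium alkoxide of 6; no stereocentre takes part in bond making or breaking.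

**Step 14**
Reactants: 18 (2'S)-bis-allylic ether
Product: 21 (2E,5R,6E,11S,12R)-5-(tert-butyldimethylsilyloxy)-1-[5-methoxy-3-methyl-2-(triisopropylsilyloxy)phenyl]-3,7,11-trimethyl-12,13-bis(triethylsilyloxy)trideca-2,6-diene, via lithiated ether 19 (not isolated), via lithium alkoxide 20 (not isolated)
Conditions: n-BuLi (1.5 equiv), THF, −78 → −40 °C; then TBSOTf, −78 → 0 °C
Reagents that add atoms: tert-butyldimethylsilyl trifluoromethanesulfonate CC(C)(C)[Si](C)(C)OS(=O)(=O)C(F)(F)F
Why: n-BuLi should remove a proton from the OCH2 carbon (C5'), the only secondary α-oxygenated allylic position (the competing C2'–H is tertiary), and the α-alkoxyallyllithium 19 then undergoes a concerted suprafacial [2,3]-sigmatropic (Wittig) shift through a five-membered envelope transition state in which C5' bonds to the unsubstituted methylene terminus C4' while the C2'–O bond breaks. The closest known reaction type is the [2,3]-Wittig rearrangement of bis-allylic ethers of secondary 2-methylallylic alcohols with 1,3-transfer of chirality; no ring is closed. The new C2'=C3' alkene should be E because the ArCH2 group on C2' takes the pseudo-equatorial (outside) position of the envelope and so avoids A(1,3) strain with the C4' methylene, as is general for stabilized α-oxy carbanions. C5' is controlled by the C2' stereocentre: the (S)-C2'–O bond fixes which face of C3'=C4' is attacked, and the alkenyl group on the carbanion sits exo, away from the C3' methyl, which together should translate (S)-C2' into (R)-C5'. The step needs regioselective lithiation, [2,3] over [1,2] shift and retention of the C6'=C7' geometry; these should be secured by the tertiary nature of the competing C–H, by the unhindered terminus at low temperature, and by the two alkyl groups on C7' that keep the charge on C5' and so disfavour rotation of the allyl anion. Silylation of alkoxide 20 in the same flask protects O5' and excludes an anionic oxy-Cope shift of the 1,5-dien-3-olate.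

**Step 15**
Reactants: 21 (2E,5R,6E,11S,12R)-5-(tert-butyldimethylsilyloxy)-1-[5-methoxy-3-methyl-2-(triisopropylsilyloxy)phenyl]-3,7,11-trimethyl-12,13-bis(triethylsilyloxy)trideca-2,6-diene
Product: 22 (2R,3S,7E,9R,10E)-9-(tert-butyldimethylsilyloxy)-12-[5-methoxy-3-methyl-2-(triisopropylsilyloxy)phenyl]-3,7,10-trimethyl-2-(triethylsilyloxy)dodeca-7,10-dienal
Conditions: (COCl)2, DMSO, CH2Cl2, −78 → −30 °C; then Et3N, −78 °C → 0 °C
Reagents that add atoms: none
Why: Under Swern conditions a primary triethylsilyl ether is converted directly into the aldehyde because activated DMSO attacks the less hindered Si–O bond, while the secondary TES, TBS and aryl TIPS ethers should survive; low temperature should prevent epimerization at C12'.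

**Step 16**
Reactants: 22 (2R,3S,7E,9R,10E)-9-(tert-butyldimethylsilyloxy)-12-[5-methoxy-3-methyl-2-(triisopropylsilyloxy)phenyl]-3,7,10-trimethyl-2-(triethylsilyloxy)dodeca-7,10-dienal
Product: 23 (2E,5R,6E,11S,12R)-5-(tert-butyldimethylsilyloxy)-1-[5-methoxy-3-methyl-2-(triisopropylsilyloxy)phenyl]-3,7,11,15-tetramethyl-12-(triethylsilyloxy)hexadeca-2,6,14-trien-13-ol (mixture of C13 epimers)
Conditions: 2-methylprop-1-enylmagnesium bromide, THF, −78 °C; cold NH4Cl quench
Reagents that add atoms: 2-methylprop-1-enylmagnesium bromide CC(C)=C[Mg]Br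
Why: Grignard addition to the α-silyloxy aldehyde at low temperature (cold quench to avoid 1,2-silyl migration); the new C13' centre is of no consequence because it is oxidized in the next step.

**Step 17**
Reactants: 23 (2E,5R,6E,11S,12R)-5-(tert-butyldimethylsilyloxy)-1-[5-methoxy-3-methyl-2-(triisopropylsilyloxy)phenyl]-3,7,11,15-tetramethyl-12-(triethylsilyloxy)hexadeca-2,6,14-trien-13-ol
Product: 24 (2E,5R,6E,11S,12R)-5-(tert-butyldimethylsilyloxy)-1-[5-methoxy-3-methyl-2-(triisopropylsilyloxy)phenyl]-3,7,11,15-tetramethyl-12-(triethylsilyloxy)hexadeca-2,6,14-trien-13-one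
Conditions: Dess–Martin periodinane, NaHCO3, CH2Cl2, 0 °C → rt
Reagents that add atoms: none
Why: Dess–Martin oxidation of the only free (allylic) alcohol to the enone under buffered conditions that should not epimerize C12'.

**Step 18**
Reactants: 24 (2E,5R,6E,11S,12R)-5-(tert-butyldimethylsilyloxy)-1-[5-methoxy-3-methyl-2-(triisopropylsilyloxy)phenyl]-3,7,11,15-tetramethyl-12-(triethylsilyloxy)hexadeca-2,6,14-trien-13-one
Product: 25 (2E,5R,6E,11S,12R)-5,12-dihydroxy-1-(2-hydroxy-5-methoxy-3-methylphenyl)-3,7,11,15-tetramethylhexadeca-2,6,14-trien-13-one (CNP0156407.1)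
Conditions: TBAF, AcOH (1:1), THF, 0 °C → rt
Reagents that add atoms: none
Why: Fluoride cleaves the aryl TIPS, secondary TBS and TES ethers in one operation; buffering with acetic acid should protect the α'-hydroxy enone from epimerization at C12' and from 5-endo oxa-Michael closure.

**Compound list**

1 | 4-methoxy-2-methylphenol | COc1ccc(O)c(C)c1 | starting material
2 | 1-bromo-3-methylbut-2-ene (prenyl bromide) | CC(C)=CCBr | starting material
3 | 4-methoxy-2-methyl-6-(3-methylbut-2-en-1-yl)phenol | COc1cc(C)c(O)c(CC=C(C)C)c1 | intermediate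
4 | triisopropyl[4-methoxy-2-methyl-6-(3-methylbut-2-en-1-yl)phenoxy]silane | COc1cc(C)c(O[Si](C(C)C)(C(C)C)C(C)C)c(CC=C(C)C)c1 | intermediate
5 | (S)-3-{[5-methoxy-3-methyl-2-(triisopropylsilyloxy)phenyl]methyl}-2,2-dimethyloxirane | COc1cc(C)c(O[Si](C(C)C)(C(C)C)C(C)C)c(C[C@@H]2OC2(C)C)c1 | intermediate
6 | (S)-1-[5-methoxy-3-methyl-2-(triisopropylsilyloxy)phenyl]-3-methylbut-3-en-2-ol | COc1cc(C)c(O[Si](C(C)C)(C(C)C)C(C)C)c(C[C@H](O)C(C)=C)c1 | intermediate
7 | (S)-citronellal, (S)-3,7-dimethyloct-6-enal | CC(C)=CCC[C@H](C)CC=O | starting material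
8 | (2R,3S)-2-(anilinooxy)-3,7-dimethyloct-6-enal | CC(C)=CCC[C@H](C)[C@@H](ONc1ccccc1)C=O | intermediate (not isolated)
9 | (2R,3S)-2-(anilinooxy)-3,7-dimethyloct-6-en-1-ol | CC(C)=CCC[C@H](C)[C@@H](ONc1ccccc1)CO | intermediate
10 | (2R,3S)-3,7-dimethyloct-6-ene-1,2-diol | CC(C)=CCC[C@H](C)[C@@H](O)CO | intermediate
11 | (2R,3S)-3,7-dimethyl-1,2-bis(triethylsilyloxy)oct-6-ene | CC(C)=CCC[C@H](C)[C@@H](O[Si](CC)(CC)CC)CO[Si](CC)(CC)CC | intermediate
12 | (4S,5R)-4-methyl-5,6-bis(triethylsilyloxy)hexan-1-ol | OCCC[C@H](C)[C@@H](O[Si](CC)(CC)CC)CO[Si](CC)(CC)CC | intermediate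
13 | (2R,3S)-6-iodo-3-methyl-1,2-bis(triethylsilyloxy)hexane | ICCC[C@H](C)[C@@H](O[Si](CC)(CC)CC)CO[Si](CC)(CC)CC | intermediate
14 | (2R,3S)-3-methyl-1,2-bis(triethylsilyloxy)oct-7-yne | C#CCCC[C@H](C)[C@@H](O[Si](CC)(CC)CC)CO[Si](CC)(CC)CC | intermediate
15 | dimethyl[(1E,6S,7R)-2,6-dimethyl-7,8-bis(triethylsilyloxy)oct-1-en-1-yl]alane | C[Al](C)/C=C(\C)CCC[C@H](C)[C@@H](O[Si](CC)(CC)CC)CO[Si](CC)(CC)CC | intermediate (not isolated)
16 | (2E,7S,8R)-3,7-dimethyl-8,9-bis(triethylsilyloxy)non-2-en-1-ol | OC/C=C(\C)CCC[C@H](C)[C@@H](O[Si](CC)(CC)CC)CO[Si](CC)(CC)CC | intermediate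
17 | (2E,7S,8R)-1-bromo-3,7-dimethyl-8,9-bis(triethylsilyloxy)non-2-ene | BrC/C=C(\C)CCC[C@H](C)[C@@H](O[Si](CC)(CC)CC)CO[Si](CC)(CC)CC | intermediate
18 | (2'S)-bis-allylic ether: O2' of 6 alkylated with the allyl unit of 17 | COc1cc(C)c(O[Si](C(C)C)(C(C)C)C(C)C)c(C[C@H](OC/C=C(\C)CCC[C@H](C)[C@@H](O[Si](CC)(CC)CC)CO[Si](CC)(CC)CC)C(C)=C)c1 | intermediate
19 | ether 18 lithiated at the OCH carbon (C5') | COc1cc(C)c(O[Si](C(C)C)(C(C)C)C(C)C)c(C[C@H](OC([Li])/C=C(\C)CCC[C@H](C)[C@@H](O[Si](CC)(CC)CC)CO[Si](CC)(CC)CC)C(C)=C)c1 | intermediate (not isolated)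
20 | lithium (2E,5R,6E,11S,12R)-1-aryl-3,7,11-trimethyl-12,13-bis(triethylsilyloxy)trideca-2,6-dien-5-olate (aryl = 5-methoxy-3-methyl-2-(triisopropylsilyloxy)phenyl) | [Li+].COc1cc(C)c(O[Si](C(C)C)(C(C)C)C(C)C)c(C/C=C(\C)C[C@@H]([O-])/C=C(\C)CCC[C@H](C)[C@@H](O[Si](CC)(CC)CC)CO[Si](CC)(CC)CC)c1 | intermediate (not isolated)
21 | (2E,5R,6E,11S,12R)-5-(tert-butyldimethylsilyloxy)-1-[5-methoxy-3-methyl-2-(triisopropylsilyloxy)phenyl]-3,7,11-trimethyl-12,13-bis(triethylsilyloxy)trideca-2,6-diene | COc1cc(C)c(O[Si](C(C)C)(C(C)C)C(C)C)c(C/C=C(\C)C[C@@H](O[Si](C)(C)C(C)(C)C)/C=C(\C)CCC[C@H](C)[C@@H](O[Si](CC)(CC)CC)CO[Si](CC)(CC)CC)c1 | intermediate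
22 | (2R,3S,7E,9R,10E)-9-(tert-butyldimethylsilyloxy)-12-[5-methoxy-3-methyl-2-(triisopropylsilyloxy)phenyl]-3,7,10-trimethyl-2-(triethylsilyloxy)dodeca-7,10-dienal | COc1cc(C)c(O[Si](C(C)C)(C(C)C)C(C)C)c(C/C=C(\C)C[C@@H](O[Si](C)(C)C(C)(C)C)/C=C(\C)CCC[C@H](C)[C@@H](O[Si](CC)(CC)CC)C=O)c1 | intermediate
23 | (2E,5R,6E,11S,12R)-5-(tert-butyldimethylsilyloxy)-1-[5-methoxy-3-methyl-2-(triisopropylsilyloxy)phenyl]-3,7,11,15-tetramethyl-12-(triethylsilyloxy)hexadeca-2,6,14-trien-13-ol (C13 epimers) | COc1cc(C)c(O[Si](C(C)C)(C(C)C)C(C)C)c(C/C=C(\C)C[C@@H](O[Si](C)(C)C(C)(C)C)/C=C(\C)CCC[C@H](C)[C@@H](O[Si](CC)(CC)CC)C(O)C=C(C)C)c1 | intermediate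
24 | (2E,5R,6E,11S,12R)-5-(tert-butyldimethylsilyloxy)-1-[5-methoxy-3-methyl-2-(triisopropylsilyloxy)phenyl]-3,7,11,15-tetramethyl-12-(triethylsilyloxy)hexadeca-2,6,14-trien-13-one | COc1cc(C)c(O[Si](C(C)C)(C(C)C)C(C)C)c(C/C=C(\C)C[C@@H](O[Si](C)(C)C(C)(C)C)/C=C(\C)CCC[C@H](C)[C@@H](O[Si](CC)(CC)CC)C(=O)C=C(C)C)c1 | intermediate
25 | (2E,5R,6E,11S,12R)-5,12-dihydroxy-1-(2-hydroxy-5-methoxy-3-methylphenyl)-3,7,11,15-tetramethylhexadeca-2,6,14-trien-13-one | COc1cc(C)c(O)c(C/C=C(\C)C[C@@H](O)/C=C(\C)CCC[C@H](C)[C@@H](O)C(=O)C=C(C)C)c1 | target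

**Step count and risks**

Total steps: 18. Longest linear sequence: 14 steps (steps 5–18, from 7 to 25); the arene branch (steps 1–4) joins at step 13.

Steps most likely to fail:

1. **Step 14 (key step).** Lithiation may be slow or may stray to the C2'–H or the arene. The allyl anion may rotate and erode the C6'=C7' geometry. Exo selection may be incomplete and lower the transfer of chirality. A [1,2]-shift may compete. The fallback keeps the rearrangement but moves the C6'=C7' alkene to a later stage; it sets out from 6 and 13 and returns at 21. Alcohol 6 is O-propargylated (NaH, propargyl bromide, THF) to the propargyl ether F1. Its terminal acetylide (n-BuLi, 1 equiv, THF/DMPU, −78 °C → rt) is alkylated with iodide 13 to the alkynyl ether F2. n-BuLi at −78 °C should now lithiate only the much more acidic propargylic OCH2, and the [2,3]-Wittig shift should give the propargylic alcohol F3 with the same E selectivity and sense of chirality transfer. Hydroxyl-directed trans-hydroalumination with Red-Al followed by iodine should give the (Z)-iodoalkene F4. Negishi methylation (MeZnCl, Pd(PPh3)4, THF) should put the C7' methyl in with retention and give the free C5' alcohol F5, which is silylated (TBSOTf, 2,6-lutidine) to 21.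

2. **Step 1.** O-Alkylation and over-alkylation may compete with ortho C-alkylation of the phenoxide. The fallback replaces direct C-alkylation by O-alkylation and a sigmatropic shift; it sets out from 1 and returns at 3. Pd(0)-catalysed O-allylation of 1 with tert-butyl 2-methylbut-3-en-2-yl carbonate (Pd(PPh3)4, THF) should give the aryl 1,1-dimethylallyl ether F6. Aromatic Claisen rearrangement (N,N-diethylaniline, 180 °C) should then move the allyl unit, with allylic inversion, to the only free ortho position and give 3.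

3. **Step 15.** The primary TES ether may be cleaved incompletely, the secondary silyl ethers may be lost under the acidic activation, or C12' may epimerize. The fallback separates deprotection from oxidation; it sets out from 21 and returns at 22. Buffered HF·pyridine (pyridine, THF, 0 °C) should remove only the primary TES group and give the primary alcohol F7, which is oxidized under Parikh–Doering conditions (SO3·pyridine, DMSO, iPr2NEt, 0 °C) to 22.

**Further compounds**

F1 | step 14 | triisopropyl{4-methoxy-2-methyl-6-[(2S)-3-methyl-2-(prop-2-yn-1-yloxy)but-3-en-1-yl]phenoxy}silane | COc1cc(C)c(O[Si](C(C)C)(C(C)C)C(C)C)c(C[C@H](OCC#C)C(C)=C)c1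
F2 | step 14 | (2'S)-alkynyl ether: O2' of 6 carrying the (7S,8R)-7-methyl-8,9-bis(triethylsilyloxy)non-2-yn-1-yl group | COc1cc(C)c(O[Si](C(C)C)(C(C)C)C(C)C)c(C[C@H](OCC#CCCC[C@H](C)[C@@H](O[Si](CC)(CC)CC)CO[Si](CC)(CC)CC)C(C)=C)c1
F3 | step 14 | (2E,5R,11S,12R)-1-[5-methoxy-3-methyl-2-(triisopropylsilyloxy)phenyl]-3,11-dimethyl-12,13-bis(triethylsilyloxy)tridec-2-en-6-yn-5-ol | COc1cc(C)c(O[Si](C(C)C)(C(C)C)C(C)C)c(C/C=C(\C)C[C@@H](O)C#CCCC[C@H](C)[C@@H](O[Si](CC)(CC)CC)CO[Si](CC)(CC)CC)c1
F4 | step 14 | (2E,5R,6Z,11S,12R)-7-iodo-1-[5-methoxy-3-methyl-2-(triisopropylsilyloxy)phenyl]-3,11-dimethyl-12,13-bis(triethylsilyloxy)trideca-2,6-dien-5-ol | COc1cc(C)c(O[Si](C(C)C)(C(C)C)C(C)C)c(C/C=C(\C)C[C@@H](O)/C=C(\I)CCC[C@H](C)[C@@H](O[Si](CC)(CC)CC)CO[Si](CC)(CC)CC)c1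
F5 | step 14 | (2E,5R,6E,11S,12R)-1-[5-methoxy-3-methyl-2-(triisopropylsilyloxy)phenyl]-3,7,11-trimethyl-12,13-bis(triethylsilyloxy)trideca-2,6-dien-5-ol | COc1cc(C)c(O[Si](C(C)C)(C(C)C)C(C)C)c(C/C=C(\C)C[C@@H](O)/C=C(\C)CCC[C@H](C)[C@@H](O[Si](CC)(CC)CC)CO[Si](CC)(CC)CC)c1
F6 | step 1 | 4-methoxy-2-methyl-1-[(2-methylbut-3-en-2-yl)oxy]benzene | COc1ccc(OC(C)(C)C=C)c(C)c1
F7 | step 15 | (2R,3S,7E,9R,10E)-9-(tert-butyldimethylsilyloxy)-12-[5-methoxy-3-methyl-2-(triisopropylsilyloxy)phenyl]-3,7,10-trimethyl-2-(triethylsilyloxy)dodeca-7,10-dien-1-ol | COc1cc(C)c(O[Si](C(C)C)(C(C)C)C(C)C)c(C/C=C(\C)C[C@@H](O[Si](C)(C)C(C)(C)C)/C=C(\C)CCC[C@H](C)[C@@H](O[Si](CC)(CC)CC)CO)c1
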